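**Plan**
- Cuts: the ring bond C1–C14 together with the lactone bond O14–C16 (made last), C1=C15 (cross-metathesis bringing C15–C17), C8–C9 and C8–C19 (two successive carbanion additions to one C8 acyl group), C2–C3 (allylation), and O–C4 of the oxolane.
- Forward order: the oxolane first (C3–C8 from (S)-glycidol and a methallyl unit, Os-catalysed oxidative cyclisation), then C1/C2, then the C9–C14 chain from (S)-citronellal at C8, then the acrylate; the 14-membered carbocycle and the γ-lactone close together in the final C–C bond formation.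
- Enabling feature: the cis-fused α-methylene-γ-lactone O14–C14–C1–C15(=C17)–C16, with O14 syn to O13, is the retron of a chelation-controlled 2-(alkoxycarbonyl)allyl-metal addition to an α-alkoxy aldehyde, so the ring bond C1–C14 can itself be the macrocyclisation.
- Stereochemistry: C7 from (S)-glycidol; C4 from the cis-selective oxidative cyclisation; C3 from reagent-controlled allylboration; C8 from Cram-chelate addition of MeMgBr (oxolane oxygen); C12 from (S)-citronellal; C13 from L-proline α-aminoxylation; C1 and C14 in the key step (Z-allyl geometry, O13 chelate).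

Key step: step 18

Assumption: atoms carry cembrane numbers throughout (ring C1–C14, acrylate C15–C17, methyls C18 on C4, C19 on C8, C20 on C12); 1, 2, 10, 22 and the (+)-Ipc2B(allyl) solution are taken as commercial.

Step 1
Reactants: 1 (S)-glycidol; 2 2-methylallylmagnesium chloride
Product: 3 (2R)-5-methylhex-5-ene-1,2-diol
Conditions: 2 (2.5 equiv), CuI (10 mol%), THF, −40 → 0 °C; aq. NH4Cl
Reagents that add atoms: none
Why: Cu(I)-catalysed Grignard opening of the terminal epoxide at its CH2 carbon (SN2) leaves the chiral-pool carbinol centre C7 untouched, the first equivalent of Grignard reagent only deprotonating the hydroxyl.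

Step 2
Reactants: 3 (2R)-5-methylhex-5-ene-1,2-diol
Product: 4 [(2S,5R)-2-methyloxolane-2,5-diyl]dimethanol
Conditions: OsO4 (5 mol%), Me3NO·2H2O, TFA, acetone/H2O, rt
Reagents that add atoms: trimethylamine N-oxide (C[N+](C)(C)[O-])
Why: Os-catalysed oxidative cyclisation of a 1,2-diol onto an alkene (Donohoe type), in which the Os(VI) diolate delivers O7 and an oxo ligand syn across the 1,1-disubstituted alkene in a [3+2] manner that is known to give only 2,5-cis oxolanes, so the quaternary C4 is set with C3 cis to C8.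

Step 3
Reactants: 4 [(2S,5R)-2-methyloxolane-2,5-diyl]dimethanol
Product: 5 (1R,5S)-5-methyl-3,8-dioxabicyclo[3.2.1]octan-2-one
Conditions: TEMPO (20 mol%), PhI(OAc)2, CH2Cl2, rt
Reagents that add atoms: none
Why: TEMPO/PhI(OAc)2 oxidative lactonisation, in which the oxoammonium ion should oxidise the unhindered CH2OH on C7 faster than the neopentyl CH2OH on quaternary C4, the cis-disposed hydroxy aldehyde closing to the bridged lactol that is oxidised on to the lactone.

Step 4
Reactants: 5 (1R,5S)-5-methyl-3,8-dioxabicyclo[3.2.1]octan-2-one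
Product: 6 (2R,5S)-5-(hydroxymethyl)-N-methoxy-N,5-dimethyloxolane-2-carboxamide
Conditions: Me(MeO)NH·HCl, i-PrMgCl, THF, −20 → 0 °C
Reagents that add atoms: N,O-dimethylhydroxylamine hydrochloride (CNOC.Cl)
Why: Weinreb aminolysis of the bridged lactone by the chloromagnesium amide frees the C3 hydroxyl and leaves C8 as an acyl group that will accept exactly one carbanion later.

Step 5
Reactants: 6 (2R,5S)-5-(hydroxymethyl)-N-methoxy-N,5-dimethyloxolane-2-carboxamide
Product: 7 (2R,5S)-5-formyl-N-methoxy-N,5-dimethyloxolane-2-carboxamide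
Conditions: Dess–Martin periodinane, NaHCO3, CH2Cl2, 0 °C → rt
Reagents that add atoms: none
Why: Dess–Martin oxidation of the neopentyl primary alcohol gives a non-enolisable α-alkoxy aldehyde, the Weinreb amide being inert.

Step 6
Reactants: 7 (2R,5S)-5-formyl-N-methoxy-N,5-dimethyloxolane-2-carboxamide
Product: 8 (2R,5S)-5-[(1R)-1-hydroxybut-3-en-1-yl]-N-methoxy-N,5-dimethyloxolane-2-carboxamide
Conditions: (+)-Ipc2B(allyl), Et2O, −78 °C; then NaOH, H2O2, 0 °C
Reagents that add atoms: (+)-B-allyldiisopinocampheylborane, from (−)-α-pinene (C=CCB([C@H]1C[C@H]2C[C@@H]([C@@H]1C)C2(C)C)[C@H]1C[C@H]2C[C@@H]([C@@H]1C)C2(C)C)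
Why: Brown allylboration through a chair six-membered transition state, in which the isopinocampheyl groups of the (−)-α-pinene-derived reagent direct the allyl group to the Re face of the aldehyde (the α-quaternary centre offers little bias of its own) and so set (3R), the amide being untouched at −78 °C.

Step 7
Reactants: 8 (2R,5S)-5-[(1R)-1-hydroxybut-3-en-1-yl]-N-methoxy-N,5-dimethyloxolane-2-carboxamide
Product: 9 (2R,5S)-5-[(1R)-1-(tert-butyldimethylsilyloxy)but-3-en-1-yl]-N-methoxy-N,5-dimethyloxolane-2-carboxamide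
Conditions: TBSOTf, 2,6-lutidine, CH2Cl2, −78 → 0 °C
Reagents that add atoms: tert-butyldimethylsilyl triflate (CC(C)(C)[Si](C)(C)OS(=O)(=O)C(F)(F)F)
Why: Silylation of the hindered secondary alcohol with the silyl triflate masks O3, the one oxygen that must stay unacetylated at the end.

Step 8
Reactants: 10 (S)-citronellal
Product: 12 (2R,3S)-3,7-dimethyl-2-(phenylaminooxy)oct-6-en-1-ol, via α-aminoxy aldehyde 11 (not isolated)
Conditions: PhNO, L-proline (20 mol%), CHCl3, 4 °C; then NaBH4, EtOH, 0 °C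
Reagents that add atoms: nitrosobenzene (O=Nc1ccccc1)
Why: Proline-catalysed enamine α-aminoxylation, in which the enamine of L-proline attacks the oxygen of nitrosobenzene under hydrogen-bond direction by the carboxylic acid and sets (13R) under catalyst control, the aldehyde being reduced at once so that the new centre cannot epimerise.

Step 9
Reactants: 12 (2R,3S)-3,7-dimethyl-2-(phenylaminooxy)oct-6-en-1-ol
Product: 13 (2R,3S)-3,7-dimethyloct-6-ene-1,2-diol
Conditions: Zn dust, AcOH, rt
Reagents that add atoms: none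
Why: Reductive N–O bond cleavage by zinc in acetic acid frees the diol without touching the trisubstituted alkene.

Step 10
Reactants: 13 (2R,3S)-3,7-dimethyloct-6-ene-1,2-diol
Product: 14 (4R)-2-(4-methoxyphenyl)-4-[(2S)-6-methylhept-5-en-2-yl]-1,3-dioxolane (both C2 epimers)
Conditions: 4-MeOC6H4CH(OMe)2, PPTS (cat.), CH2Cl2, rt
Reagents that add atoms: 4-methoxybenzaldehyde dimethyl acetal (COC(OC)c1ccc(OC)cc1)
Why: Acid-catalysed transacetalisation gives the p-methoxybenzylidene acetal, which protects O13 and O14 together and already contains the later O13 PMB ether.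

Step 11
Reactants: 14 (4R)-2-(4-methoxyphenyl)-4-[(2S)-6-methylhept-5-en-2-yl]-1,3-dioxolane
Product: 16 (4S)-4-[(4R)-2-(4-methoxyphenyl)-1,3-dioxolan-4-yl]pentan-1-ol, via aldehyde 15 (not isolated)
Conditions: OsO4 (2 mol%), NaIO4, 2,6-lutidine, dioxane/H2O, rt; then NaBH4, MeOH, 0 °C
Reagents that add atoms: sodium periodate ([Na+].[O-]I(=O)(=O)=O)
Why: Lemieux–Johnson cleavage of the only alkene followed by borohydride reduction turns the isopropylidene terminus into the C9 alcohol and spares the electron-rich acetal that ozone could attack.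

Step 12
Reactants: 16 (4S)-4-[(4R)-2-(4-methoxyphenyl)-1,3-dioxolan-4-yl]pentan-1-ol
Product: 17 (4R)-4-[(2S)-5-iodopentan-2-yl]-2-(4-methoxyphenyl)-1,3-dioxolane
Conditions: I2, PPh3, imidazole, CH2Cl2, 0 °C → rt
Reagents that add atoms: iodine (II)
Why: Appel-type iodination (Garegg–Samuelsson) of the primary alcohol under basic conditions that the acetal tolerates.

Step 13
Reactants: 17 (4R)-4-[(2S)-5-iodopentan-2-yl]-2-(4-methoxyphenyl)-1,3-dioxolane; 9 (2R,5S)-5-[(1R)-1-(tert-butyldimethylsilyloxy)but-3-en-1-yl]-N-methoxy-N,5-dimethyloxolane-2-carboxamide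
Product: 19 C8 ketone joining the oxolane to the C9–C14 chain, via organolithium 18 (not isolated)
Conditions: 17, t-BuLi (2.1 equiv), Et2O/pentane, −78 °C; then 9, −78 → −40 °C; aq. NH4Cl
Reagents that add atoms: none
Why: Lithium–iodine exchange gives the primary alkyllithium, whose addition to the Weinreb amide stops at the chelated tetrahedral intermediate, so the C8–C9 bond forms as a ketone without over-addition and without epimerisation at C7.

Step 14
Reactants: 19 C8 ketone
Product: 20 tertiary alcohol (8S)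
Conditions: MeMgBr, Et2O/CH2Cl2, −78 °C
Reagents that add atoms: methylmagnesium bromide (C[Mg]Br)
Why: Cram-chelate Grignard addition to an α-alkoxy ketone, in which magnesium bridges the carbonyl oxygen and the oxolane oxygen and methyl adds from the face of C7–H and not of C6, which gives (8S) with the chain already on C8.

Step 15
Reactants: 20 tertiary alcohol
Product: 21 primary alcohol with O13 PMB ether
Conditions: DIBAL (5 equiv), CH2Cl2, −78 → 0 °C; Rochelle salt
Reagents that add atoms: none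
Why: Reductive opening of the p-methoxybenzylidene acetal by DIBAL, in which aluminium binds the less hindered primary oxygen O14 and hydride is delivered to the acetal carbon, so the PMB group stays on the secondary O13 and the C14 hydroxyl is freed.

Step 16
Reactants: 21 primary alcohol with O13 PMB ether; 22 methyl 2-(bromomethyl)acrylate
Product: 23 (Z)-allylic bromide
Conditions: 22 (5 equiv), Hoveyda–Grubbs II (10 mol%), CH2Cl2, 40 °C
Reagents that add atoms: none
Why: Olefin cross-metathesis of the terminal alkene with an excess of the 1,1-disubstituted acrylate releases ethene and should give the more stable trisubstituted enoate with C2 trans to the ester, which is the (Z)-2-(bromomethyl)alk-2-enoate.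

Step 17
Reactants: 23 (Z)-allylic bromide
Product: 24 seco aldehyde
Conditions: Dess–Martin periodinane, NaHCO3, CH2Cl2, 0 °C → rt
Reagents that add atoms: none
Why: Buffered Dess–Martin oxidation gives the α-alkoxy aldehyde without epimerisation at C13 and leaves the tertiary alcohol and the allylic bromide untouched.

Step 18
Reactants: 24 seco aldehyde
Product: 26 macrocyclic α-methylene-γ-lactone with O13 PMB ether, via hydroxy ester 25 (not isolated)
Conditions: In powder, THF/H2O (1:1), slow addition to ca. 2 mM, rt; then PPTS (cat.), CH2Cl2, rt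
Reagents that add atoms: none
Why: Indium inserts into the allylic C17–Br bond and the γ-substituted 2-(methoxycarbonyl)allylindium adds through its γ-carbon C1 to the C14 aldehyde (SE2′) in a chair six-membered transition state; the closest known reaction type is the In-, Zn- or Cr-mediated Barbier 2-(alkoxycarbonyl)allylation of aldehydes to α-methylene-γ-butyrolactones, which is also known as a macrocyclisation. The 14-membered carbocycle closes by this intramolecular C1–C14 bond formation, and the γ-lactone closes by 5-exo-trig attack of the new O14 hydroxyl on the C16 ester with loss of methanol. The C1/C14 relationship is controlled by the alkene geometry: in the (Z)-bromide C2 is cis to C17, takes the axial place in the chair and leads to the syn adduct, which is the cis-fused lactone. The face of the aldehyde is controlled by C13: indium bridges the aldehyde oxygen and the O13 ether oxygen (Cram chelate), the allyl group enters anti to C12, and O14 ends up syn to O13. The step needs intra- over intermolecular addition, secured by slow addition at high dilution, and γ- over α-attack, which is the inherent mode of allylindium reagents; the tertiary C8 hydroxyl, the silyl ether and the PMB ether are inert in aqueous THF.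

Step 19
Reactants: 26 macrocyclic lactone with O13 PMB ether
Product: 27 8,13-diol
Conditions: DDQ, CH2Cl2/pH 7 buffer, 0 °C → rt
Reagents that add atoms: none
Why: Oxidative PMB cleavage by DDQ (hydride abstraction, then hydrolysis of the benzylic oxocarbenium ion) frees O13 and leaves the silyl ether and the electron-poor methylene lactone alone.

Step 20
Reactants: 27 8,13-diol
Product: 28 8,13-diacetate with O3 silyl ether
Conditions: Ac2O, DMAP, Et3N, CH2Cl2, rt → 40 °C
Reagents that add atoms: acetic anhydride (CC(=O)OC(C)=O)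
Why: DMAP-catalysed acetylation, fast at the secondary C13 hydroxyl and on prolonged reaction at the tertiary C8 hydroxyl, while O3 is silylated and any conjugate addition of DMAP to the methylene lactone is reversible.

Step 21
Reactants: 28 8,13-diacetate with O3 silyl ether
Product: 29 target
Conditions: HF·pyridine, pyridine, THF, 0 °C → rt
Reagents that add atoms: none
Why: Buffered fluoride desilylation removes the TBS group from O3 without cleaving the two acetates or adding to the methylene lactone.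

**Compound list**
1 | (S)-glycidol, (2S)-oxiran-2-ylmethanol | OC[C@H]1CO1 | starting material
2 | 2-methylallylmagnesium chloride | CC(=C)C[Mg]Cl | starting material
3 | (2R)-5-methylhex-5-ene-1,2-diol | OC[C@H](O)CCC(C)=C | intermediate
4 | [(2S,5R)-2-methyloxolane-2,5-diyl]dimethanol (cis) | OC[C@H]1CC[C@](C)(O1)CO | intermediate
5 | (1R,5S)-5-methyl-3,8-dioxabicyclo[3.2.1]octan-2-one | O=C1[C@H]2CC[C@](C)(O2)CO1 | intermediate
6 | (2R,5S)-5-(hydroxymethyl)-N-methoxy-N,5-dimethyloxolane-2-carboxamide | OC[C@]1(C)CC[C@@H](O1)C(=O)N(C)OC | intermediate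
7 | (2R,5S)-5-formyl-N-methoxy-N,5-dimethyloxolane-2-carboxamide | O=C[C@]1(C)CC[C@@H](O1)C(=O)N(C)OC | intermediate
8 | (2R,5S)-5-[(1R)-1-hydroxybut-3-en-1-yl]-N-methoxy-N,5-dimethyloxolane-2-carboxamide | C=CC[C@@H](O)[C@]1(C)CC[C@@H](O1)C(=O)N(C)OC | intermediate
9 | (2R,5S)-5-[(1R)-1-(tert-butyldimethylsilyloxy)but-3-en-1-yl]-N-methoxy-N,5-dimethyloxolane-2-carboxamide | C=CC[C@@H](O[Si](C)(C)C(C)(C)C)[C@]1(C)CC[C@@H](O1)C(=O)N(C)OC | intermediate
10 | (S)-citronellal, (3S)-3,7-dimethyloct-6-enal | CC(C)=CCC[C@H](C)CC=O | starting material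
11 | (2R,3S)-3,7-dimethyl-2-(phenylaminooxy)oct-6-enal | CC(C)=CCC[C@H](C)[C@@H](ONc1ccccc1)C=O | intermediate
12 | (2R,3S)-3,7-dimethyl-2-(phenylaminooxy)oct-6-en-1-ol | CC(C)=CCC[C@H](C)[C@@H](ONc1ccccc1)CO | intermediate
13 | (2R,3S)-3,7-dimethyloct-6-ene-1,2-diol | CC(C)=CCC[C@H](C)[C@@H](O)CO | intermediate
14 | (4R)-2-(4-methoxyphenyl)-4-[(2S)-6-methylhept-5-en-2-yl]-1,3-dioxolane (both C2 epimers) | CC(C)=CCC[C@H](C)[C@@H]1COC(O1)c1ccc(OC)cc1 | intermediate
15 | (4S)-4-[(4R)-2-(4-methoxyphenyl)-1,3-dioxolan-4-yl]pentanal | O=CCC[C@H](C)[C@@H]1COC(O1)c1ccc(OC)cc1 | intermediate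
16 | (4S)-4-[(4R)-2-(4-methoxyphenyl)-1,3-dioxolan-4-yl]pentan-1-ol | OCCC[C@H](C)[C@@H]1COC(O1)c1ccc(OC)cc1 | intermediate
17 | (4R)-4-[(2S)-5-iodopentan-2-yl]-2-(4-methoxyphenyl)-1,3-dioxolane | ICCC[C@H](C)[C@@H]1COC(O1)c1ccc(OC)cc1 | intermediate
18 | {(4S)-4-[(4R)-2-(4-methoxyphenyl)-1,3-dioxolan-4-yl]pentyl}lithium | [Li]CCC[C@H](C)[C@@H]1COC(O1)c1ccc(OC)cc1 | intermediate
19 | (5S)-1-{(2R,5S)-5-[(1R)-1-(tert-butyldimethylsilyloxy)but-3-en-1-yl]-5-methyloxolan-2-yl}-5-[(4R)-2-(4-methoxyphenyl)-1,3-dioxolan-4-yl]hexan-1-one | C=CC[C@@H](O[Si](C)(C)C(C)(C)C)[C@]1(C)CC[C@@H](O1)C(=O)CCC[C@H](C)[C@@H]1COC(O1)c1ccc(OC)cc1 | intermediate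
20 | (2S,6S)-2-{(2R,5S)-5-[(1R)-1-(tert-butyldimethylsilyloxy)but-3-en-1-yl]-5-methyloxolan-2-yl}-6-[(4R)-2-(4-methoxyphenyl)-1,3-dioxolan-4-yl]heptan-2-ol | C=CC[C@@H](O[Si](C)(C)C(C)(C)C)[C@]1(C)CC[C@@H](O1)[C@@](C)(O)CCC[C@H](C)[C@@H]1COC(O1)c1ccc(OC)cc1 | intermediate
21 | (2R,3S,7S)-7-{(2R,5S)-5-[(1R)-1-(tert-butyldimethylsilyloxy)but-3-en-1-yl]-5-methyloxolan-2-yl}-2-(4-methoxybenzyloxy)-3-methyloctane-1,7-diol | C=CC[C@@H](O[Si](C)(C)C(C)(C)C)[C@]1(C)CC[C@@H](O1)[C@@](C)(O)CCC[C@H](C)[C@@H](OCc1ccc(OC)cc1)CO | intermediate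
22 | methyl 2-(bromomethyl)acrylate | C=C(CBr)C(=O)OC | starting material
23 | methyl (2Z,5R)-2-(bromomethyl)-5-(tert-butyldimethylsilyloxy)-5-{(2S,5R)-5-[(2S,6S,7R)-2,8-dihydroxy-7-(4-methoxybenzyloxy)-6-methyloctan-2-yl]-2-methyloxolan-2-yl}pent-2-enoate | COC(=O)/C(CBr)=C/C[C@@H](O[Si](C)(C)C(C)(C)C)[C@]1(C)CC[C@@H](O1)[C@@](C)(O)CCC[C@H](C)[C@@H](OCc1ccc(OC)cc1)CO | intermediate
24 | methyl (2Z,5R)-2-(bromomethyl)-5-(tert-butyldimethylsilyloxy)-5-{(2S,5R)-5-[(2S,6S,7R)-2-hydroxy-7-(4-methoxybenzyloxy)-6-methyl-8-oxooctan-2-yl]-2-methyloxolan-2-yl}pent-2-enoate | COC(=O)/C(CBr)=C/C[C@@H](O[Si](C)(C)C(C)(C)C)[C@]1(C)CC[C@@H](O1)[C@@](C)(O)CCC[C@H](C)[C@@H](OCc1ccc(OC)cc1)C=O | intermediate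
25 | methyl (1S,3R,4S,7R,8S,12S,13R,14R)-4,7-epoxy-8,14-dihydroxy-13-(4-methoxybenzyloxy)-3-(tert-butyldimethylsilyloxy)cembr-15(17)-en-16-oate (14-membered carbocycle, lactone not yet closed) | COC(=O)C(=C)[C@@H]1C[C@@H](O[Si](C)(C)C(C)(C)C)[C@]2(C)CC[C@@H](O2)[C@@](C)(O)CCC[C@H](C)[C@@H](OCc3ccc(OC)cc3)[C@@H]1O | intermediate
26 | (1S,3R,4S,7R,8S,12S,13R,14R)-4,7-epoxy-8-hydroxy-13-(4-methoxybenzyloxy)-3-(tert-butyldimethylsilyloxy)cembr-15(17)-en-16,14-olide | C=C1C(=O)O[C@H]2[C@H](OCc4ccc(OC)cc4)[C@@H](C)CCC[C@](C)(O)[C@H]3CC[C@](C)(O3)[C@H](O[Si](C)(C)C(C)(C)C)C[C@@H]12 | intermediate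
27 | (1S,3R,4S,7R,8S,12S,13R,14R)-4,7-epoxy-8,13-dihydroxy-3-(tert-butyldimethylsilyloxy)cembr-15(17)-en-16,14-olide | C=C1C(=O)O[C@H]2[C@H](O)[C@@H](C)CCC[C@](C)(O)[C@H]3CC[C@](C)(O3)[C@H](O[Si](C)(C)C(C)(C)C)C[C@@H]12 | intermediate
28 | (1S,3R,4S,7R,8S,12S,13R,14R)-8,13-diacetoxy-4,7-epoxy-3-(tert-butyldimethylsilyloxy)cembr-15(17)-en-16,14-olide | C=C1C(=O)O[C@H]2[C@H](OC(C)=O)[C@@H](C)CCC[C@](C)(OC(C)=O)[C@H]3CC[C@](C)(O3)[C@H](O[Si](C)(C)C(C)(C)C)C[C@@H]12 | intermediate
29 | (1S,3R,4S,7R,8S,12S,13R,14R)-8,13-diacetoxy-4,7-epoxy-3-hydroxycembr-15(17)-en-16,14-olide | C=C1C(=O)O[C@H]2[C@H](OC(C)=O)[C@@H](C)CCC[C@](C)(OC(C)=O)[C@H]3CC[C@](C)(O3)[C@H](O)C[C@@H]12 | target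

**Count**
Total steps: 21. Longest linear sequence: 16 steps (steps 1–7, then 13–21); the citronellal branch (steps 8–12) joins at step 13.

**Steps most likely to fail**

Step 18. The allylindium may be protonated or may add intermolecularly before the ring closes, and the PMB ether may chelate too weakly to control the aldehyde face. The fallback separates formation of the nucleophile from the addition and uses an external chelating Lewis acid. It sets out from bromide 23, which is stannylated ((Bu3Sn)2, Pd(PPh3)4, THF) to the primary allylstannane F1. Dess–Martin oxidation gives the stannyl aldehyde F2. Treatment of F2 at high dilution with MgBr2·OEt2 in CH2Cl2 (Keck-type chelation between the aldehyde and O13, open SE2′ transition state that favours the syn adduct, as in the known intramolecular allylstannane macrocyclisations of cembranoids) should give hydroxy ester 25. Acid-catalysed lactonisation returns the route to 26.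

Step 16. The hindered, electron-poor 1,1-disubstituted acrylate may turn over slowly, the allylic bromide may consume catalyst, and 21 may homodimerise. The fallback builds the bromomethyl enoate from an aldehyde instead. It sets out from alkene 21, which is cleaved (OsO4, NaIO4, 2,6-lutidine) to the β-silyloxy aldehyde F3. Morita–Baylis–Hillman reaction with methyl acrylate (DABCO) gives the adduct F4 as a mixture of carbinol epimers. Allylic bromination with transposition (NBS, Me2S, CH2Cl2, 0 °C, selective for the allylic hydroxyl) comes back to 23.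

Step 3. The two primary hydroxyls of 4 may not be distinguished well enough in the oxidation, which would give the regioisomeric lactone. The fallback distinguishes them by steric protection and builds the C3 side first. It sets out from diol 4, whose unhindered hydroxyl is tritylated (TrCl, Et3N, DMAP) to the trityl ether F5. Dess–Martin oxidation gives the aldehyde F6, Brown allylation with (+)-Ipc2B(allyl) the homoallylic alcohol F7, and TBSOTf the silyl ether F8. Detritylation (ZnBr2, CH2Cl2/MeOH) gives the primary alcohol F9, oxidation (TEMPO, PhI(OAc)2, MeCN/H2O) the acid F10, and coupling with Me(MeO)NH·HCl (EDC, HOBt, Et3N) comes back to Weinreb amide 9.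

Further compounds
F1 | step 18 | methyl (2Z,5R)-5-(tert-butyldimethylsilyloxy)-5-{(2S,5R)-5-[(2S,6S,7R)-2,8-dihydroxy-7-(4-methoxybenzyloxy)-6-methyloctan-2-yl]-2-methyloxolan-2-yl}-2-(tributylstannylmethyl)pent-2-enoate | COC(=O)/C(C[Sn](CCCC)(CCCC)CCCC)=C/C[C@@H](O[Si](C)(C)C(C)(C)C)[C@]1(C)CC[C@@H](O1)[C@@](C)(O)CCC[C@H](C)[C@@H](OCc1ccc(OC)cc1)CO
F2 | step 18 | methyl (2Z,5R)-5-(tert-butyldimethylsilyloxy)-5-{(2S,5R)-5-[(2S,6S,7R)-2-hydroxy-7-(4-methoxybenzyloxy)-6-methyl-8-oxooctan-2-yl]-2-methyloxolan-2-yl}-2-(tributylstannylmethyl)pent-2-enoate | COC(=O)/C(C[Sn](CCCC)(CCCC)CCCC)=C/C[C@@H](O[Si](C)(C)C(C)(C)C)[C@]1(C)CC[C@@H](O1)[C@@](C)(O)CCC[C@H](C)[C@@H](OCc1ccc(OC)cc1)C=O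
F3 | step 16 | (3R)-3-(tert-butyldimethylsilyloxy)-3-{(2S,5R)-5-[(2S,6S,7R)-2,8-dihydroxy-7-(4-methoxybenzyloxy)-6-methyloctan-2-yl]-2-methyloxolan-2-yl}propanal | O=CC[C@@H](O[Si](C)(C)C(C)(C)C)[C@]1(C)CC[C@@H](O1)[C@@](C)(O)CCC[C@H](C)[C@@H](OCc1ccc(OC)cc1)CO
F4 | step 16 | methyl (5R)-5-(tert-butyldimethylsilyloxy)-5-{(2S,5R)-5-[(2S,6S,7R)-2,8-dihydroxy-7-(4-methoxybenzyloxy)-6-methyloctan-2-yl]-2-methyloxolan-2-yl}-3-hydroxy-2-methylidenepentanoate (both C3 epimers) | COC(=O)C(=C)C(O)C[C@@H](O[Si](C)(C)C(C)(C)C)[C@]1(C)CC[C@@H](O1)[C@@](C)(O)CCC[C@H](C)[C@@H](OCc1ccc(OC)cc1)CO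
F5 | step 3 | [(2S,5R)-2-methyl-5-(trityloxymethyl)oxolan-2-yl]methanol | OC[C@]1(C)CC[C@@H](O1)COC(c1ccccc1)(c1ccccc1)c1ccccc1
F6 | step 3 | (2S,5R)-2-methyl-5-(trityloxymethyl)oxolane-2-carbaldehyde | O=C[C@]1(C)CC[C@@H](O1)COC(c1ccccc1)(c1ccccc1)c1ccccc1
F7 | step 3 | (1R)-1-[(2S,5R)-2-methyl-5-(trityloxymethyl)oxolan-2-yl]but-3-en-1-ol | C=CC[C@@H](O)[C@]1(C)CC[C@@H](O1)COC(c1ccccc1)(c1ccccc1)c1ccccc1
F8 | step 3 | tert-butyldimethyl{(1R)-1-[(2S,5R)-2-methyl-5-(trityloxymethyl)oxolan-2-yl]but-3-en-1-yloxy}silane | C=CC[C@@H](O[Si](C)(C)C(C)(C)C)[C@]1(C)CC[C@@H](O1)COC(c1ccccc1)(c1ccccc1)c1ccccc1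
F9 | step 3 | {(2R,5S)-5-[(1R)-1-(tert-butyldimethylsilyloxy)but-3-en-1-yl]-5-methyloxolan-2-yl}methanol | C=CC[C@@H](O[Si](C)(C)C(C)(C)C)[C@]1(C)CC[C@@H](O1)CO
F10 | step 3 | (2R,5S)-5-[(1R)-1-(tert-butyldimethylsilyloxy)but-3-en-1-yl]-5-methyloxolane-2-carboxylic acid | C=CC[C@@H](O[Si](C)(C)C(C)(C)C)[C@]1(C)CC[C@@H](O1)C(=O)O
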